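**Plan**

1. Retrosynthesis: the six O-benzyl groups come off last. Ring C is then cut at C4–C4a together with O1–C8a, giving a ring-A aryne (C4a≡C8a) and an open C2–C3–C4 chain that carries O1 as a free benzylic alcohol and C4 as a Weinreb amide.
2. Enabling feature: ring A is fully substituted and its two ring-fusion carbons are flanked differently, C5–O beside C4a and C8–CH2Ar beside C8a. An O-nucleophile therefore adds at C8a and the carbanion appears at C4a, six atoms from C4.
3. Forward, ring A: ortho-bromination of 3,5-bis(benzyloxy)phenol, exhaustive C-benzylation of the two remaining positions, then conversion of Br/OH into SiMe3/OTf.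
4. Forward, chain and ring C: an auxiliary-controlled anti-glycolate aldol gives the chain; ring C is then made in one flask by O-arylation and C4–C4a closure.
5. Stereochemistry: C2 and C3 (both R) are set in the anti aldol by the (S)-oxazolidinethione; the O1–C2 bond is never made or broken afterwards and C3 is never enolisable before the final neutral hydrogenolysis.

Key step: step 7

Assumption: the anti-glycolate aldol of step 5 (open transition state) is taken to use the opposite enolate face to the Evans-syn aldol of this auxiliary class, so the (S)-auxiliary gives the (2R,3R) adduct; were the sense opposite, the (R)-auxiliary would be used and nothing else would change.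

**Route**

Step 1
Reactants: 1 3,5-bis(benzyloxy)phenol
Product: 2 3,5-bis(benzyloxy)-2-bromophenol
Conditions: NBS (1.0 equiv), i-Pr2NH (10 mol %), CH2Cl2, −78 → 0 °C
Reagents that add atoms: N-bromosuccinimide, O=C1CCC(=O)N1Br
Why: Electrophilic aromatic bromination; amine-mediated delivery through the phenolic O–H should favour the position ortho to OH over the para position, which lies between two benzyloxy groups, and one equivalent at low temperature limits dibromination.

Step 2
Reactants: 2 3,5-bis(benzyloxy)-2-bromophenol; 3 4-(benzyloxy)benzyl alcohol (2.3 equiv)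
Product: 6 3,5-bis(benzyloxy)-4,6-bis[4-(benzyloxy)benzyl]-2-bromophenol, via 6-monobenzyl phenol 4 (not isolated), via 4-monobenzyl phenol 5 (not isolated)
Conditions: Sc(OTf)3 (5 mol %), MeNO2, rt → 40 °C
Reagents that add atoms: none
Why: Friedel–Crafts benzylation by the p-alkoxybenzyl cation; only two ring positions are free and both are ortho/para to three oxygens, so exhaustive substitution should converge on one product through either 4 or 5, while bromine blocks the future C4a.

Step 3
Reactants: 6 3,5-bis(benzyloxy)-4,6-bis[4-(benzyloxy)benzyl]-2-bromophenol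
Product: 9 3,5-bis(benzyloxy)-4,6-bis[4-(benzyloxy)benzyl]-2-(trimethylsilyl)phenyl trifluoromethanesulfonate, via aryl silyl ether 7 (not isolated), via lithium phenoxide 8 (not isolated)
Conditions: HMDS, THF, 70 °C, then evaporate; n-BuLi, THF, −100 → −78 °C; Tf2O, −78 °C → rt
Reagents that add atoms: hexamethyldisilazane, C[Si](C)(C)N[Si](C)(C)C; trifluoromethanesulfonic anhydride, O=S(=O)(OS(=O)(=O)C(F)(F)F)C(F)(F)F
Why: O-silylation, bromine–lithium exchange, 1,3 O→C silyl shift (retro-Brook rearrangement) and O-triflation, the standard one-flask route from 2-bromophenols to 2-silylaryl triflates; exchange at −100 °C should outrun deprotonation of the benzylic CH2 groups.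

Step 4
Reactants: 10 (S)-4-benzyl-1,3-oxazolidine-2-thione; 11 (benzyloxy)acetyl chloride
Product: 12 (S)-4-benzyl-3-[(benzyloxy)acetyl]-1,3-oxazolidine-2-thione
Conditions: Et3N, CH2Cl2, 0 °C → rt
Reagents that add atoms: none
Why: N-acylation of the auxiliary by an acid chloride under amine base, a routine preparation of N-glycolyl oxazolidinethiones.

Step 5
Reactants: 12 (S)-4-benzyl-3-[(benzyloxy)acetyl]-1,3-oxazolidine-2-thione; 13 4-(benzyloxy)benzaldehyde
Product: 15 (S)-4-benzyl-3-[(2R,3R)-2-(benzyloxy)-3-[4-(benzyloxy)phenyl]-3-hydroxypropanoyl]-1,3-oxazolidine-2-thione, via titanium enolate 14 (not isolated)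
Conditions: TiCl4 (1.1 equiv), i-Pr2NEt (1.1 equiv), CH2Cl2, −78 °C; then 13 premixed with TiCl4 (2 equiv), −78 °C; cold aq. NH4Cl
Reagents that add atoms: none
Why: Anti-selective titanium glycolate aldol; the Z-enolate 14 meets an aldehyde already bound to a second TiCl4, so the closed chair is unavailable and an open transition state should give the anti adduct, with the auxiliary benzyl group shielding one enolate face to set C2 and C3 as R,R.

Step 6
Reactants: 15 (S)-4-benzyl-3-[(2R,3R)-2-(benzyloxy)-3-[4-(benzyloxy)phenyl]-3-hydroxypropanoyl]-1,3-oxazolidine-2-thione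
Product: 16 (2R,3R)-2-(benzyloxy)-3-[4-(benzyloxy)phenyl]-3-hydroxy-N-methoxy-N-methylpropanamide
Conditions: MeNHOMe·HCl, imidazole, CH2Cl2, rt
Reagents that add atoms: N,O-dimethylhydroxylamine hydrochloride, CNOC.Cl
Why: Aminolysis of the activated N-acyl oxazolidinethione to the Weinreb amide with release of the auxiliary; the conditions are too mild for epimerisation or retro-aldol cleavage.

Step 7
Reactants: 16 (2R,3R)-2-(benzyloxy)-3-[4-(benzyloxy)phenyl]-3-hydroxy-N-methoxy-N-methylpropanamide; 9 3,5-bis(benzyloxy)-4,6-bis[4-(benzyloxy)benzyl]-2-(trimethylsilyl)phenyl trifluoromethanesulfonate (1.3 equiv)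
Product: 21 (2R,3R)-3,5,7-tris(benzyloxy)-6,8-bis[4-(benzyloxy)benzyl]-2-[4-(benzyloxy)phenyl]chroman-4-one, via potassium alkoxide 17 (not isolated), via aryne 18 (not isolated), via aryl anion 19 (not isolated), via tetrahedral adduct 20 (not isolated)
Conditions: KH (1.0 equiv), 18-crown-6, THF, 0 °C; then 9, CsF, −20 °C → rt; aq. NH4Cl at 0 °C
Reagents that add atoms: none
Why: Proposed new method: CsF strips the silyl group of 9 and triflate leaves, giving aryne 18 (C4a≡C8a); the proton-free potassium alkoxide 17 adds through oxygen at C8a, and the aryl anion 19 so formed at C4a attacks the Weinreb carbonyl six atoms away to give the chelated tetrahedral adduct 20, which should hold until the NH4Cl quench releases ketone 21. The closest known reaction type is the fluoride-induced annulation of arynes with salicylate esters to xanthones (O-arylation, then intramolecular acyl substitution by the aryl anion), joined to the Parham-type closure of an aryl carbanion onto a Weinreb amide; what is new is the aliphatic, stereodefined β-alkoxide as the O-nucleophile. Ring C closes by the C4–C4a bond in a 6-exo-trig attack of the C4a carbanion on the amide carbon, O1–C8a having formed an instant before. No stereocentre is made: C2 and C3 arrive from 16 and stay as they are, because the O1–C2 bond is not touched, the alkoxide is the only base, and the ketone stays masked in 20 until the quench, so C3 cannot enolise and ring C cannot open. The step needs regioselective addition to an aryne whose flanks differ, and this should be secured by the C5 benzyloxy group beside C4a: its inductive pull distorts the aryne so that the nucleophile enters at the remote carbon C8a and charge builds at C4a next to the C–O bond, against which the C8 benzyl group beside C8a offers only a modest steric bias. It also needs acyl capture to beat protonation of 19, which the absence of any O–H (KH gives H2) and the intramolecular six-membered delivery to the Weinreb amide should secure.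

Step 8
Reactants: 21 (2R,3R)-3,5,7-tris(benzyloxy)-6,8-bis[4-(benzyloxy)benzyl]-2-[4-(benzyloxy)phenyl]chroman-4-one
Product: 22 gericudranin D, (2R,3R)-3,5,7-trihydroxy-6,8-bis(4-hydroxybenzyl)-2-(4-hydroxyphenyl)chroman-4-one
Conditions: H2 (1 atm), 10% Pd/C, EtOAc–MeOH, rt
Reagents that add atoms: none
Why: Hydrogenolysis of all six benzyl ethers under neutral conditions, which should leave the trans-2,3 stereodiad, the ring-C ether and the diarylmethane links intact if the reaction is stopped at the calculated uptake.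

**Compound list**

1 | 3,5-bis(benzyloxy)phenol | Oc1cc(OCc2ccccc2)cc(OCc2ccccc2)c1 | starting material
2 | 3,5-bis(benzyloxy)-2-bromophenol | Oc1cc(OCc2ccccc2)cc(OCc2ccccc2)c1Br | intermediate
3 | 4-(benzyloxy)benzyl alcohol | OCc1ccc(OCc2ccccc2)cc1 | starting material
4 | 3,5-bis(benzyloxy)-6-[4-(benzyloxy)benzyl]-2-bromophenol | Oc1c(Br)c(OCc2ccccc2)cc(OCc2ccccc2)c1Cc1ccc(OCc2ccccc2)cc1 | intermediate
5 | 3,5-bis(benzyloxy)-4-[4-(benzyloxy)benzyl]-2-bromophenol | Oc1cc(OCc2ccccc2)c(Cc2ccc(OCc3ccccc3)cc2)c(OCc2ccccc2)c1Br | intermediate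
6 | 3,5-bis(benzyloxy)-4,6-bis[4-(benzyloxy)benzyl]-2-bromophenol | Oc1c(Br)c(OCc2ccccc2)c(Cc2ccc(OCc3ccccc3)cc2)c(OCc2ccccc2)c1Cc1ccc(OCc2ccccc2)cc1 | intermediate
7 | [3,5-bis(benzyloxy)-4,6-bis[4-(benzyloxy)benzyl]-2-bromophenoxy]trimethylsilane | C[Si](C)(C)Oc1c(Br)c(OCc2ccccc2)c(Cc2ccc(OCc3ccccc3)cc2)c(OCc2ccccc2)c1Cc1ccc(OCc2ccccc2)cc1 | intermediate
8 | lithium 3,5-bis(benzyloxy)-4,6-bis[4-(benzyloxy)benzyl]-2-(trimethylsilyl)phenoxide | [Li+].[O-]c1c([Si](C)(C)C)c(OCc2ccccc2)c(Cc2ccc(OCc3ccccc3)cc2)c(OCc2ccccc2)c1Cc1ccc(OCc2ccccc2)cc1 | intermediate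
9 | 3,5-bis(benzyloxy)-4,6-bis[4-(benzyloxy)benzyl]-2-(trimethylsilyl)phenyl trifluoromethanesulfonate | O=S(=O)(Oc1c([Si](C)(C)C)c(OCc2ccccc2)c(Cc2ccc(OCc3ccccc3)cc2)c(OCc2ccccc2)c1Cc1ccc(OCc2ccccc2)cc1)C(F)(F)F | intermediate
10 | (S)-4-benzyl-1,3-oxazolidine-2-thione | S=C1OC[C@H](Cc2ccccc2)N1 | starting material
11 | (benzyloxy)acetyl chloride | O=C(Cl)COCc1ccccc1 | starting material
12 | (S)-4-benzyl-3-[(benzyloxy)acetyl]-1,3-oxazolidine-2-thione | S=C1OC[C@H](Cc2ccccc2)N1C(=O)COCc1ccccc1 | intermediate
13 | 4-(benzyloxy)benzaldehyde | O=Cc1ccc(OCc2ccccc2)cc1 | starting material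
14 | Cl3Ti (Z)-enolate of 12 | S=C1OC[C@H](Cc2ccccc2)N1/C(O[Ti](Cl)(Cl)Cl)=C/OCc1ccccc1 | intermediate
15 | (S)-4-benzyl-3-[(2R,3R)-2-(benzyloxy)-3-[4-(benzyloxy)phenyl]-3-hydroxypropanoyl]-1,3-oxazolidine-2-thione | S=C1OC[C@H](Cc2ccccc2)N1C(=O)[C@H](OCc1ccccc1)[C@H](O)c1ccc(OCc2ccccc2)cc1 | intermediate
16 | (2R,3R)-2-(benzyloxy)-3-[4-(benzyloxy)phenyl]-3-hydroxy-N-methoxy-N-methylpropanamide | CON(C)C(=O)[C@H](OCc1ccccc1)[C@H](O)c1ccc(OCc2ccccc2)cc1 | intermediate
17 | potassium alkoxide of 16 | [K+].CON(C)C(=O)[C@H](OCc1ccccc1)[C@H]([O-])c1ccc(OCc2ccccc2)cc1 | intermediate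
18 | 3,5-bis(benzyloxy)-4,6-bis[4-(benzyloxy)benzyl]benzyne | C1#CC(OCc2ccccc2)=C(Cc2ccc(OCc3ccccc3)cc2)C(OCc2ccccc2)=C1Cc1ccc(OCc2ccccc2)cc1 | intermediate
19 | (2R,3R)-2-(benzyloxy)-3-[4-(benzyloxy)phenyl]-3-{3,5-bis(benzyloxy)-2,4-bis[4-(benzyloxy)benzyl]-6-potassiophenoxy}-N-methoxy-N-methylpropanamide | [K+].CON(C)C(=O)[C@H](OCc1ccccc1)[C@H](Oc1[c-]c(OCc2ccccc2)c(Cc2ccc(OCc3ccccc3)cc2)c(OCc2ccccc2)c1Cc1ccc(OCc2ccccc2)cc1)c1ccc(OCc2ccccc2)cc1 | intermediate
20 | potassium (2R,3R)-3,5,7-tris(benzyloxy)-6,8-bis[4-(benzyloxy)benzyl]-2-[4-(benzyloxy)phenyl]-4-[methoxy(methyl)amino]chroman-4-olate | [K+].[O-]C1(N(C)OC)c2c(OCc3ccccc3)c(Cc3ccc(OCc4ccccc4)cc3)c(OCc3ccccc3)c(Cc3ccc(OCc4ccccc4)cc3)c2O[C@H](c2ccc(OCc3ccccc3)cc2)[C@H]1OCc1ccccc1 | intermediate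
21 | (2R,3R)-3,5,7-tris(benzyloxy)-6,8-bis[4-(benzyloxy)benzyl]-2-[4-(benzyloxy)phenyl]chroman-4-one | O=C1c2c(OCc3ccccc3)c(Cc3ccc(OCc4ccccc4)cc3)c(OCc3ccccc3)c(Cc3ccc(OCc4ccccc4)cc3)c2O[C@H](c2ccc(OCc3ccccc3)cc2)[C@H]1OCc1ccccc1 | intermediate
22 | gericudranin D, (2R,3R)-3,5,7-trihydroxy-6,8-bis(4-hydroxybenzyl)-2-(4-hydroxyphenyl)chroman-4-one | O=C1c2c(O)c(Cc3ccc(O)cc3)c(O)c(Cc3ccc(O)cc3)c2O[C@H](c2ccc(O)cc2)[C@H]1O | target

**Totals**

Total step count: 8. Longest linear sequence: 5 steps (1, 2, 3, 7, 8 or 4, 5, 6, 7, 8).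

**Steps most likely to fail**

Step 7 (proposed new method). What may go wrong: protonation of the aryl anion or retro-aldol cleavage of the alkoxide before the acyl group is captured, or addition to the aryne in the wrong sense. Fallback with known chemistry, setting out from F6 (with 13 and 6) and returning at 21: O1–C2 is made by inversion and the ring closed by a classical anionic cyclisation. The syn-selective titanium aldol of F6 (the enantiomer of 12, made from the (R)-auxiliary and 11 as in step 4) with 13 (TiCl4, i-Pr2NEt, N-methylpyrrolidinone, closed transition state) should give the syn aldol adduct F1. MeNHOMe·HCl/imidazole converts it into the syn Weinreb amide F2. Mitsunobu etherification of bromophenol 6 with F2 (PPh3, DIAD, toluene) inverts the carbinol carbon and gives the aryl ether bromide F3. Bromine–lithium exchange with t-BuLi at −100 °C, Parham cyclisation onto the Weinreb amide and aqueous quench then give 21.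

Step 2. What may go wrong: stalling after the first benzylation at the crowded second position, or electrophilic attack at the bromine-bearing carbon with loss or migration of bromine. Fallback, setting out from 2 and returning at 6: the benzyl groups are installed by cross-coupling instead of by a cation. Iodination of 2 with NIS (2.2 equiv, MeCN) at the two free positions gives the diiodophenol F4. Twofold Negishi coupling with 4-(benzyloxy)benzylzinc chloride (Pd(OAc)2, SPhos, THF), in which the two C–I bonds should react ahead of the hindered C–Br bond, gives 6.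

Step 5. What may go wrong: erosion of anti/syn control, or ionisation of the p-alkoxybenzylic titanium aldolate under excess TiCl4 with scrambling of the carbinol centre. Fallback, setting out from 13 and returning at 16: a reagent-controlled Mukaiyama aldol replaces the auxiliary. Aldehyde 13 and (Z)-2-(benzyloxy)-1-(ethylsulfanyl)-1-(trimethylsilyloxy)ethene under Sn(OTf)2, a proline-derived chiral diamine (antipode chosen for the R,R product) and Bu2Sn(OAc)2 in CH2Cl2 at −78 °C should give the anti thioester F5. MeNHOMe·HCl/i-PrMgCl (THF, −20 °C) converts F5 into 16.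

**Further compounds**

F1 | step 7 | (R)-4-benzyl-3-[(2R,3S)-2-(benzyloxy)-3-[4-(benzyloxy)phenyl]-3-hydroxypropanoyl]-1,3-oxazolidine-2-thione | S=C1OC[C@@H](Cc2ccccc2)N1C(=O)[C@H](OCc1ccccc1)[C@@H](O)c1ccc(OCc2ccccc2)cc1
F2 | step 7 | (2R,3S)-2-(benzyloxy)-3-[4-(benzyloxy)phenyl]-3-hydroxy-N-methoxy-N-methylpropanamide | CON(C)C(=O)[C@H](OCc1ccccc1)[C@@H](O)c1ccc(OCc2ccccc2)cc1
F3 | step 7 | (2R,3R)-2-(benzyloxy)-3-[4-(benzyloxy)phenyl]-3-{3,5-bis(benzyloxy)-4,6-bis[4-(benzyloxy)benzyl]-2-bromophenoxy}-N-methoxy-N-methylpropanamide | CON(C)C(=O)[C@H](OCc1ccccc1)[C@H](Oc1c(Br)c(OCc2ccccc2)c(Cc2ccc(OCc3ccccc3)cc2)c(OCc2ccccc2)c1Cc1ccc(OCc2ccccc2)cc1)c1ccc(OCc2ccccc2)cc1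
F4 | step 2 | 3,5-bis(benzyloxy)-2-bromo-4,6-diiodophenol | Oc1c(Br)c(OCc2ccccc2)c(I)c(OCc2ccccc2)c1I
F5 | step 5 | S-ethyl (2R,3R)-2-(benzyloxy)-3-[4-(benzyloxy)phenyl]-3-hydroxypropanethioate | CCSC(=O)[C@H](OCc1ccccc1)[C@H](O)c1ccc(OCc2ccccc2)cc1
F6 | step 7 | (R)-4-benzyl-3-[(benzyloxy)acetyl]-1,3-oxazolidine-2-thione | S=C1OC[C@@H](Cc2ccccc2)N1C(=O)COCc1ccccc1
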